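Readings and results are calculated for an exercise; noise was put on by code.

At early times the teal run already empties its substrate, from 19.0% at 0.250 h to 0.5% at 1.50 h, so a ledger of where the substrate went can soon be drawn up.

| setting | amber | teal | Saturday's | Wednesday's | Tuesday's | Sunday's |
|---|---|---|---|---|---|---|
| substrate | 0.19 M | 0.19 M | 0.19 M | 0.19 M (fed, over 2.5 h) | 0.19 M (fed, over 15 min) | 0.19 M |
| partner | 0.90 equiv | 1.8 equiv | 0.900 equiv | 0.900 equiv | 0.900 equiv | 0.900 equiv (fed, over 2.5 h) |
| remark | run made earlier | run made earlier | everything together at the start | all else is in the flask from the start; the feed brings no volume worth counting | all else is in the flask from the start; the feed brings no volume worth counting | all else is in the flask from the start; the feed brings no volume worth counting |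
| time |  |  | 12 h | 12 h | 12 h | 12 h |

| run | time / h | target / % | substrate / % |
|---|---|---|---|
| amber | 3.00 | 43.5 | 0.2 |
| amber | 6.00 | 40.8 | 0.6 |
| amber | 10.0 | 40.4 | 0 |
| amber | 12.0 | 39.3 | 0 |
| teal | 0.250 | 19.8 | 19.0 |
| teal | 0.667 | 51.5 | 3.1 |
| teal | 1.50 | 61.5 | 0.5 |
| teal | 4.00 | 54.9 | 0.5 |

(each reading ± 0.5 percentage points)

- a species is counted by the substrate in it: one homo product counts as two
- candidate steps: target <-> isomer of the product; substrate <-> open intermediate; partner -> second intermediate; 2 open intermediate -> homo product; open intermediate -> decomposed reagent; open intermediate + second intermediate -> target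

1. which flask leads in amount of target, in percent of the substrate charged ("all alike" within 1.5 percentage points) (Saturday's / Wednesday's / Tuesday's / Sunday's / all alike)
2. how much target is there at the end, in percent of the substrate charged: Saturday's
3. how much target is there at the end, in percent of the substrate charged: Wednesday's
4. how much target is there at the end, in percent of the substrate charged: Tuesday's
5. how much target is there at the end, in percent of the substrate charged: Sunday's

1. In the amber run at 12.0 h, the substrate reads 0% and the target 39.3%. The remaining 60.7% of the charge therefore sits in species that were not read.

2. These two entries make one quantity. The amber run gives σ = 0.719 equiv⁻¹, where σ is a selectivity factor: target divided by all other substrate, per equivalent of partner.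

3. The teal ledger at its last reading, 4.00 h, holds 54.9% of target and gives σ = 0.676 equiv⁻¹. Twice the partner went with a ratio of target to the rest 1.88 times as large, but these readings stand at different times, 12.0 h and 4.00 h, and two runs make no law. With 0.19 M of substrate, target ≈ σe/(1 + σe), with e the equivalents of partner, is therefore a working estimate and not a rule.

4. This reckoning puts Saturday's, which repeats the amber recipe, near 39.3%. A feed then counts as a correction to σ.

5. The forecast names Wednesday's as leader, with 39.5% for Saturday's, 58% for Wednesday's, 41% for Tuesday's and 23% for Sunday's. Its ground for Wednesday's is that the feed “matches substrate supply to second-intermediate formation”. That value corresponds to σ = 1.53 equiv⁻¹, twice the amber value.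

6. The flasks give 39.7% for Saturday's, 43.2% for Wednesday's, 40.6% for Tuesday's and 25.2% for Sunday's. Wednesday's leads, as forecast, but with 43.2% rather than 58%.

    target ⇌ isomer of the product (K = 0.551, k = 0.00387 min⁻¹)
    substrate ⇌ open intermediate (K = 9.10, k = 0.131 min⁻¹)
    partner → second intermediate (k = 0.123 min⁻¹)
    2 open intermediate → homo product (k = 0.0287 L mol⁻¹ min⁻¹)
    open intermediate → decomposed reagent (k = 0.00505 min⁻¹)
    open intermediate + second intermediate → target (k = 0.150 L mol⁻¹ min⁻¹)

Wednesday's result corresponds to σ = 0.844 equiv⁻¹, a correction of 1.17 times the amber value. In Wednesday's flask half of the partner's turnover is done by 0.0940 h, and half of the substrate's opening only by 1.43 h, much later. Second intermediate still stands at 0.0441 M after 12.0 h.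

For Wednesday's recipe with 0.230 equiv of partner instead, the amber σ gives 14.2% of target. The computed flask holds 14.0%.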